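## Retrosynthetic overview

1. The C40 chain is cut at C11=C12 and C11'=C12' (two Wittig reactions): C10 trienedial + an acetylenic C15 and a 7',8'-dihydro C15 tributylphosphonium salt.
2. Both C15 units come from one (E)-C4 vinyl triflate: Sonogashira coupling with a ring alkyne (C8–C9) and B-alkyl Suzuki coupling with a ring vinyl compound (C8'–C9').
3. Ring alkyne and ring vinyl compound both come from (R)-3-hydroxy-β-cyclocitral.
4. Ring formation: both cyclohexene rings are formed together in step 2 by a twofold Diels–Alder reaction of 4-methylpenta-1,3-diene with a glycol-tethered bis(but-2-ynoate). No ring is formed afterwards.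
5. A twofold Ipc2BH hydroboration of the resulting bis(1,4-diene) sets both (3R)-carbinols; reductive cleavage of the tether releases two ring units.

Assumption: the C10 dialdehyde and crystalline (−)-Ipc2BH (from (+)-α-pinene) are purchased; no hydroxyl protecting groups are used.

## Route

Step 1
Reactants: 1 but-2-ynoic acid (2.2 equiv); 2 ethane-1,2-diol
Product: 3 ethane-1,2-diyl bis(but-2-ynoate)
Conditions: p-TsOH (5 mol%), toluene, reflux, Dean–Stark
Reagents that add atoms: none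
Why: Fischer esterification driven to the diester by azeotropic removal of water.

Step 2
Reactants: 3 ethane-1,2-diyl bis(but-2-ynoate); 4 4-methylpenta-1,3-diene (6 equiv)
Product: 6 ethane-1,2-diyl bis(2,6,6-trimethylcyclohexa-1,4-diene-1-carboxylate), via mono-cycloadduct 5 (not isolated)
Conditions: EtAlCl2 (40 mol%), CH2Cl2, −30 → 0 °C
Reagents that add atoms: none
Why: Proposed new method: twofold Lewis-acid-catalysed Diels–Alder reaction in which each Al-complexed ynoate is attacked at its methyl-bearing β-carbon by the unsubstituted diene terminus, giving a tertiary allyl cation/aluminium allenolate pair that closes at the CMe2 terminus ("ortho" orientation, gem-dimethyl next to the ester carbon), so the (Z)-methyl group that slows a concerted reaction of this diene is tolerated; the closest known reaction types are the AlCl3-promoted Diels–Alder reaction of penta-1,3-diene with mesityl oxide (δ-damascone process, same CMe2–C(acyl) bond) and Lewis-acid-catalysed cycloadditions of alkynoates; no stereocentre is formed and both rings of the target arise here.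

Step 3
Reactants: 6 ethane-1,2-diyl bis(2,6,6-trimethylcyclohexa-1,4-diene-1-carboxylate)
Product: 8 ethane-1,2-diyl bis[(4R)-4-hydroxy-2,6,6-trimethylcyclohex-1-ene-1-carboxylate], via bis-trialkylborane 7 (not isolated)
Conditions: (−)-Ipc2BH (3 equiv), THF, −25 → 0 °C, 72 h; then 3 M NaOH, 30% H2O2, 0 → 23 °C
Reagents that add atoms: hydrogen peroxide, OO
Why: Brown asymmetric hydroboration–oxidation of a cis-disubstituted ring alkene: boron goes to C4, away from the quaternary C6, and (−)-Ipc2BH (the reagent that gives (R)-butan-2-ol from cis-but-2-ene) delivers B–H to the face that, with C5 as partner carbon, gives the (4R)-alcohol after oxidation with retention; the tetrasubstituted enoate C=C and the esters are inert, and both stereocentres of the target are set here.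

Step 4
Reactants: 8 ethane-1,2-diyl bis[(4R)-4-hydroxy-2,6,6-trimethylcyclohex-1-ene-1-carboxylate]
Product: 9 (1R)-4-(hydroxymethyl)-3,5,5-trimethylcyclohex-3-en-1-ol (2 equiv)
Conditions: LiAlH4 (4 equiv), THF, 0 → 50 °C; Fieser work-up
Reagents that add atoms: none
Why: Hydride reduction of the hindered enoate esters to allylic alcohols (cyclogeraniol type) cleaves the tether and releases two ring units; the carbinol centre is untouched.

Step 5
Reactants: 9 (1R)-4-(hydroxymethyl)-3,5,5-trimethylcyclohex-3-en-1-ol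
Product: 10 (4R)-4-hydroxy-2,6,6-trimethylcyclohex-1-ene-1-carbaldehyde
Conditions: MnO2 (15 equiv), CH2Cl2, 23 °C
Reagents that add atoms: none
Why: Chemoselective MnO2 oxidation of the allylic primary alcohol; the homoallylic secondary alcohol is not activated.

Step 6
Reactants: 10 (4R)-4-hydroxy-2,6,6-trimethylcyclohex-1-ene-1-carbaldehyde
Product: 11 (1R)-4-ethynyl-3,5,5-trimethylcyclohex-3-en-1-ol
Conditions: TMSCHN2 (2.3 equiv), LDA (2.4 equiv), THF, −78 → 0 °C
Reagents that add atoms: trimethylsilyldiazomethane, C[Si](C)(C)C=[N+]=[N-]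
Why: Colvin homologation (1,2-addition, Peterson-type loss of LiOSiMe3, 1,2-H shift of the alkylidene carbene); the ring hydroxyl is present as its lithium alkoxide, which cannot leave, so vinylogous elimination to safranal is suppressed.

Step 7
Reactants: 12 ethyl acetoacetate
Product: 13 ethyl (2E)-3-{[(trifluoromethyl)sulfonyl]oxy}but-2-enoate
Conditions: Tf2O (1.5 equiv), aq. Me4NOH, hexane, 5 °C
Reagents that add atoms: trifluoromethanesulfonic anhydride, O=S(=O)(OS(=O)(=O)C(F)(F)F)C(F)(F)F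
Why: O-triflation of the non-chelated tetramethylammonium enolate gives the (E)-enol triflate (OTf trans to CO2Et), a known stereoselective enol triflate synthesis.

Step 8
Reactants: 13 ethyl (2E)-3-{[(trifluoromethyl)sulfonyl]oxy}but-2-enoate
Product: 14 (2E)-4-hydroxybut-2-en-2-yl trifluoromethanesulfonate
Conditions: DIBAL-H (2.3 equiv), CH2Cl2, −78 °C; Rochelle salt
Reagents that add atoms: none
Why: DIBAL-H reduction of the ester to the allylic alcohol leaves the vinyl triflate and the alkene geometry intact at −78 °C.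

Step 9
Reactants: 11 (1R)-4-ethynyl-3,5,5-trimethylcyclohex-3-en-1-ol; 14 (2E)-4-hydroxybut-2-en-2-yl trifluoromethanesulfonate
Product: 15 (1R)-4-[(3E)-5-hydroxy-3-methylpent-3-en-1-yn-1-yl]-3,5,5-trimethylcyclohex-3-en-1-ol
Conditions: Pd(PPh3)2Cl2 (3 mol%), CuI (6 mol%), i-Pr2NH, THF, 23 °C
Reagents that add atoms: none
Why: Sonogashira coupling of the terminal enyne with the vinyl triflate proceeds with retention and fixes the 9E geometry; free hydroxyls are tolerated.

Step 10
Reactants: 15 (1R)-4-[(3E)-5-hydroxy-3-methylpent-3-en-1-yn-1-yl]-3,5,5-trimethylcyclohex-3-en-1-ol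
Product: 17 tributyl{(2E)-5-[(4R)-4-hydroxy-2,6,6-trimethylcyclohex-1-en-1-yl]-3-methylpent-2-en-4-yn-1-yl}phosphonium bromide, via allylic bromide 16 (not isolated)
Conditions: NBS, Me2S, CH2Cl2, −30 → 0 °C; aqueous wash; then n-Bu3P, EtOAc, 0 → 23 °C
Reagents that add atoms: N-bromosuccinimide, O=C1CCC(=O)N1Br; tributylphosphine, CCCCP(CCCC)CCCC
Why: Corey–Kim halogenation converts only the allylic primary alcohol into the bromide with retention of alkene geometry and SN2 quaternisation gives the salt; the tributylphosphonium group is chosen because acetylenic C15 ylides of this type keep the 9E geometry better than the triphenyl analogues.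

Step 11
Reactants: 17 tributyl{(2E)-5-[(4R)-4-hydroxy-2,6,6-trimethylcyclohex-1-en-1-yl]-3-methylpent-2-en-4-yn-1-yl}phosphonium bromide; 18 (2E,4E,6E)-2,7-dimethylocta-2,4,6-trienedial (3 equiv)
Product: 20 (2E,4E,6E,8E,10E)-13-[(4R)-4-hydroxy-2,6,6-trimethylcyclohex-1-en-1-yl]-2,7,11-trimethyltrideca-2,4,6,8,10-pentaen-12-ynal, via phosphorus ylide 19 (not isolated)
Conditions: NaOMe (1.5 equiv), CH2Cl2/MeOH, 0 → 23 °C, Ar, dark
Reagents that add atoms: none
Why: Wittig olefination of one formyl group, with mono-condensation enforced by the excess dialdehyde; the allylic trialkylphosphonium ylide gives the (E)-C11=C12 bond.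

Step 12
Reactants: 10 (4R)-4-hydroxy-2,6,6-trimethylcyclohex-1-ene-1-carbaldehyde
Product: 21 (1R)-4-ethenyl-3,5,5-trimethylcyclohex-3-en-1-ol
Conditions: Ph3PCH3Br (2.6 equiv), KOtBu (2.5 equiv), THF, 0 → 23 °C
Reagents that add atoms: methyltriphenylphosphonium bromide, C[P+](c1ccccc1)(c1ccccc1)c1ccccc1.[Br-]
Why: Wittig methylenation of the hindered enal; the excess ylide holds the ring hydroxyl as its alkoxide, which again blocks elimination.

Step 13
Reactants: 21 (1R)-4-ethenyl-3,5,5-trimethylcyclohex-3-en-1-ol; 14 (2E)-4-hydroxybut-2-en-2-yl trifluoromethanesulfonate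
Product: 23 (1R)-4-[(3E)-5-hydroxy-3-methylpent-3-en-1-yl]-3,5,5-trimethylcyclohex-3-en-1-ol, via alkyl-9-BBN 22 (not isolated)
Conditions: 9-BBN (2.3 equiv), THF, 0 → 23 °C; then 14, Pd(dppf)Cl2 (5 mol%), Ph3As (10 mol%), Cs2CO3, DMF/H2O, 23 °C
Reagents that add atoms: none
Why: 9-BBN adds anti-Markovnikov to the terminal vinyl group only (the tetrasubstituted ring alkene is inert) and the B-alkyl Suzuki–Miyaura coupling with the vinyl triflate proceeds with retention, giving the saturated C7'–C8' unit and the 9'E alkene.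

Step 14
Reactants: 23 (1R)-4-[(3E)-5-hydroxy-3-methylpent-3-en-1-yl]-3,5,5-trimethylcyclohex-3-en-1-ol
Product: 25 tributyl{(2E)-5-[(4R)-4-hydroxy-2,6,6-trimethylcyclohex-1-en-1-yl]-3-methylpent-2-en-1-yl}phosphonium bromide, via allylic bromide 24 (not isolated)
Conditions: NBS, Me2S, CH2Cl2, −30 → 0 °C; aqueous wash; then n-Bu3P, EtOAc, 0 → 23 °C
Reagents that add atoms: N-bromosuccinimide, O=C1CCC(=O)N1Br; tributylphosphine, CCCCP(CCCC)CCCC
Why: Corey–Kim halogenation of the allylic primary alcohol (no allyl cation, so 9'E is kept) followed by SN2 quaternisation; the secondary ring alcohol is not converted.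

Step 15
Reactants: 25 tributyl{(2E)-5-[(4R)-4-hydroxy-2,6,6-trimethylcyclohex-1-en-1-yl]-3-methylpent-2-en-1-yl}phosphonium bromide; 20 (2E,4E,6E,8E,10E)-13-[(4R)-4-hydroxy-2,6,6-trimethylcyclohex-1-en-1-yl]-2,7,11-trimethyltrideca-2,4,6,8,10-pentaen-12-ynal
Product: 27 (3R,3'R)-all-E-7,8-didehydro-7',8'-dihydro-β,β-carotene-3,3'-diol (CNP0178054.1), via phosphorus ylide 26 (not isolated)
Conditions: NaOMe (1.5 equiv), CH2Cl2/MeOH, 23 °C, Ar, dark; crystallisation of the all-E isomer
Reagents that add atoms: none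
Why: Wittig olefination with an allylic tributylphosphonium ylide forms the (E)-C11'=C12' bond and completes the C40 chain; both carbinol centres are remote and unaffected.

## Compound list

1 | but-2-ynoic acid | CC#CC(=O)O | starting material
2 | ethane-1,2-diol | OCCO | starting material
3 | ethane-1,2-diyl bis(but-2-ynoate) | CC#CC(=O)OCCOC(=O)C#CC | intermediate
4 | 4-methylpenta-1,3-diene | CC(C)=CC=C | starting material
5 | 2-(but-2-ynoyloxy)ethyl 2,6,6-trimethylcyclohexa-1,4-diene-1-carboxylate (mono-cycloadduct, in situ) | CC#CC(=O)OCCOC(=O)C1=C(C)CC=CC1(C)C | intermediate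
6 | ethane-1,2-diyl bis(2,6,6-trimethylcyclohexa-1,4-diene-1-carboxylate) | CC1=C(C(=O)OCCOC(=O)C2=C(C)CC=CC2(C)C)C(C)(C)C=CC1 | intermediate
7 | ethane-1,2-diyl bis[(4R)-4-(diisopinocampheylboryl)-2,6,6-trimethylcyclohex-1-ene-1-carboxylate] (in situ) | O=C(OCCOC(=O)C1=C(C)C[C@@H](B([C@@H]2C[C@@H]3C[C@H]([C@H]2C)C3(C)C)[C@@H]2C[C@@H]3C[C@H]([C@H]2C)C3(C)C)CC1(C)C)C1=C(C)C[C@@H](B([C@@H]2C[C@@H]3C[C@H]([C@H]2C)C3(C)C)[C@@H]2C[C@@H]3C[C@H]([C@H]2C)C3(C)C)CC1(C)C | intermediate
8 | ethane-1,2-diyl bis[(4R)-4-hydroxy-2,6,6-trimethylcyclohex-1-ene-1-carboxylate] | O=C(OCCOC(=O)C1=C(C)C[C@@H](O)CC1(C)C)C1=C(C)C[C@@H](O)CC1(C)C | intermediate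
9 | (1R)-4-(hydroxymethyl)-3,5,5-trimethylcyclohex-3-en-1-ol | OCC1=C(C)C[C@@H](O)CC1(C)C | intermediate
10 | (4R)-4-hydroxy-2,6,6-trimethylcyclohex-1-ene-1-carbaldehyde | O=CC1=C(C)C[C@@H](O)CC1(C)C | intermediate
11 | (1R)-4-ethynyl-3,5,5-trimethylcyclohex-3-en-1-ol | C#CC1=C(C)C[C@@H](O)CC1(C)C | intermediate
12 | ethyl acetoacetate | CCOC(=O)CC(C)=O | starting material
13 | ethyl (2E)-3-{[(trifluoromethyl)sulfonyl]oxy}but-2-enoate | CCOC(=O)/C=C(\C)OS(=O)(=O)C(F)(F)F | intermediate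
14 | (2E)-4-hydroxybut-2-en-2-yl trifluoromethanesulfonate | OC/C=C(\C)OS(=O)(=O)C(F)(F)F | intermediate
15 | (1R)-4-[(3E)-5-hydroxy-3-methylpent-3-en-1-yn-1-yl]-3,5,5-trimethylcyclohex-3-en-1-ol | OC/C=C(\C)C#CC1=C(C)C[C@@H](O)CC1(C)C | intermediate
16 | (1R)-4-[(3E)-5-bromo-3-methylpent-3-en-1-yn-1-yl]-3,5,5-trimethylcyclohex-3-en-1-ol (in situ) | BrC/C=C(\C)C#CC1=C(C)C[C@@H](O)CC1(C)C | intermediate
17 | tributyl{(2E)-5-[(4R)-4-hydroxy-2,6,6-trimethylcyclohex-1-en-1-yl]-3-methylpent-2-en-4-yn-1-yl}phosphonium bromide | CCCC[P+](CCCC)(CCCC)C/C=C(\C)C#CC1=C(C)C[C@@H](O)CC1(C)C.[Br-] | intermediate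
18 | (2E,4E,6E)-2,7-dimethylocta-2,4,6-trienedial | O=C/C(C)=C/C=C/C=C(C)/C=O | starting material
19 | tributylphosphonium ylide of 17 (in situ) | CCCCP(CCCC)(CCCC)=C/C=C(\C)C#CC1=C(C)C[C@@H](O)CC1(C)C | intermediate
20 | (2E,4E,6E,8E,10E)-13-[(4R)-4-hydroxy-2,6,6-trimethylcyclohex-1-en-1-yl]-2,7,11-trimethyltrideca-2,4,6,8,10-pentaen-12-ynal | CC1=C(C#C/C(C)=C/C=C/C(C)=C/C=C/C=C(C)/C=O)C(C)(C)C[C@H](O)C1 | intermediate
21 | (1R)-4-ethenyl-3,5,5-trimethylcyclohex-3-en-1-ol | C=CC1=C(C)C[C@@H](O)CC1(C)C | intermediate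
22 | 9-{2-[(4R)-4-(9-borabicyclo[3.3.1]nonan-9-yloxy)-2,6,6-trimethylcyclohex-1-en-1-yl]ethyl}-9-borabicyclo[3.3.1]nonane (in situ) | CC1=C(CCB2C3CCCC2CCC3)C(C)(C)C[C@H](OB2C3CCCC2CCC3)C1 | intermediate
23 | (1R)-4-[(3E)-5-hydroxy-3-methylpent-3-en-1-yl]-3,5,5-trimethylcyclohex-3-en-1-ol | OC/C=C(\C)CCC1=C(C)C[C@@H](O)CC1(C)C | intermediate
24 | (1R)-4-[(3E)-5-bromo-3-methylpent-3-en-1-yl]-3,5,5-trimethylcyclohex-3-en-1-ol (in situ) | BrC/C=C(\C)CCC1=C(C)C[C@@H](O)CC1(C)C | intermediate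
25 | tributyl{(2E)-5-[(4R)-4-hydroxy-2,6,6-trimethylcyclohex-1-en-1-yl]-3-methylpent-2-en-1-yl}phosphonium bromide | CCCC[P+](CCCC)(CCCC)C/C=C(\C)CCC1=C(C)C[C@@H](O)CC1(C)C.[Br-] | intermediate
26 | tributylphosphonium ylide of 25 (in situ) | CCCCP(CCCC)(CCCC)=C/C=C(\C)CCC1=C(C)C[C@@H](O)CC1(C)C | intermediate
27 | (3R,3'R)-all-E-7,8-didehydro-7',8'-dihydro-β,β-carotene-3,3'-diol | CC1=C(C#C/C(C)=C/C=C/C(C)=C/C=C/C=C(C)/C=C/C=C(\C)CCC2=C(C)C[C@@H](O)CC2(C)C)C(C)(C)C[C@H](O)C1 | target

## Step count and risks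

Total steps: 15. Longest linear sequence: 10 steps (1, 2, 3, 4, 5, 6, 9, 10, 11, 15).

The three steps most likely to fail:

**Step 2 (twofold cycloaddition of a diene with a (Z)-terminal methyl group).** If it fails, both rings are closed instead by a twofold Michael–aldol annulation. The fallback sets out from 2 and returns at 8. Compound 2 is acetoacetylated with 2,2,6-trimethyl-4H-1,3-dioxin-4-one (xylene, 140 °C) to ethane-1,2-diyl bis(3-oxobutanoate) F1. F1 is condensed with two equivalents of mesityl oxide (BF3·OEt2) to ethane-1,2-diyl bis(2,6,6-trimethyl-4-oxocyclohex-2-ene-1-carboxylate) F2, again closing both rings in one operation. Reagent-controlled CBS reduction with (R)-Me-CBS/BH3·SMe2 (enone C=C as the large group) gives ethane-1,2-diyl bis[(4S)-4-hydroxy-2,6,6-trimethylcyclohex-2-ene-1-carboxylate] F3. DBU (toluene, 80 °C) then moves the ring C=C into conjugation with the ester. The carbinol carbon is untouched; its descriptor changes from S to R only because the CIP ranks of its neighbours change. This gives 8.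

**Step 3 (Ipc2BH on an alkene next to a quaternary carbon: rate and ee).** The fallback sets out from 6 and returns at 9; it uses the diene type for which this hydroboration is established in zeaxanthin chemistry. Compound 6 is isomerised with DBU to the conjugated ethane-1,2-diyl bis(2,6,6-trimethylcyclohexa-1,3-diene-1-carboxylate) F4. LiAlH4 reduction gives (2,6,6-trimethylcyclohexa-1,3-dien-1-yl)methanol F5, which is protected with 2-methoxypropene/PPTS as 1-{[(2-methoxypropan-2-yl)oxy]methyl}-2,6,6-trimethylcyclohexa-1,3-diene F6. Hydroboration with the enantiomeric reagent (+)-Ipc2BH (from (−)-α-pinene), then NaOH/H2O2, gives (1R)-4-{[(2-methoxypropan-2-yl)oxy]methyl}-3,5,5-trimethylcyclohex-3-en-1-ol F7. The enantiomeric reagent is needed because boron enters the same carbon but the partner alkene carbon now lies on the other side. Dilute acetic acid removes the acetal and gives 9.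

**Step 11 (mono-Wittig with an ylide next to the enyne: selectivity and 9E integrity).** The fallback reverses the polarity so that no ylide is ever formed beside the enyne. It sets out from 15 (and uses 25 and 18) and returns at 27. Compound 15 is oxidised with MnO2 to (2E)-5-[(4R)-4-hydroxy-2,6,6-trimethylcyclohex-1-en-1-yl]-3-methylpent-2-en-4-ynal F8. Separately, 25 is condensed with excess 18 (NaOMe) to (2E,4E,6E,8E,10E)-13-[(4R)-4-hydroxy-2,6,6-trimethylcyclohex-1-en-1-yl]-2,7,11-trimethyltrideca-2,4,6,8,10-pentaenal F9. NaBH4 reduction gives (1R)-4-[(3E,5E,7E,9E,11E)-13-hydroxy-3,8,12-trimethyltrideca-3,5,7,9,11-pentaen-1-yl]-3,5,5-trimethylcyclohex-3-en-1-ol F10. NBS/Me2S and then Bu3P give tributyl{(2E,4E,6E,8E,10E)-13-[(4R)-4-hydroxy-2,6,6-trimethylcyclohex-1-en-1-yl]-2,7,11-trimethyltrideca-2,4,6,8,10-pentaen-1-yl}phosphonium bromide F11. Wittig reaction of F11 with F8 (NaOMe) gives 27.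

## Further compounds

F1 | step 2 | ethane-1,2-diyl bis(3-oxobutanoate) | CC(=O)CC(=O)OCCOC(=O)CC(C)=O
F2 | step 2 | ethane-1,2-diyl bis(2,6,6-trimethyl-4-oxocyclohex-2-ene-1-carboxylate) (C-1 epimers) | CC1=CC(=O)CC(C)(C)C1C(=O)OCCOC(=O)C1C(C)=CC(=O)CC1(C)C
F3 | step 2 | ethane-1,2-diyl bis[(4S)-4-hydroxy-2,6,6-trimethylcyclohex-2-ene-1-carboxylate] (C-1 epimers) | O=C(OCCOC(=O)C1C(C)=C[C@@H](O)CC1(C)C)C1C(C)=C[C@@H](O)CC1(C)C
F4 | step 3 | ethane-1,2-diyl bis(2,6,6-trimethylcyclohexa-1,3-diene-1-carboxylate) | CC1=C(C(=O)OCCOC(=O)C2=C(C)C=CCC2(C)C)C(C)(C)CC=C1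
F5 | step 3 | (2,6,6-trimethylcyclohexa-1,3-dien-1-yl)methanol | CC1=C(CO)C(C)(C)CC=C1
F6 | step 3 | 1-{[(2-methoxypropan-2-yl)oxy]methyl}-2,6,6-trimethylcyclohexa-1,3-diene | CC1=C(COC(C)(C)OC)C(C)(C)CC=C1
F7 | step 3 | (1R)-4-{[(2-methoxypropan-2-yl)oxy]methyl}-3,5,5-trimethylcyclohex-3-en-1-ol | CC1=C(COC(C)(C)OC)C(C)(C)C[C@H](O)C1
F8 | step 11 | (2E)-5-[(4R)-4-hydroxy-2,6,6-trimethylcyclohex-1-en-1-yl]-3-methylpent-2-en-4-ynal | O=C/C=C(\C)C#CC1=C(C)C[C@@H](O)CC1(C)C
F9 | step 11 | (2E,4E,6E,8E,10E)-13-[(4R)-4-hydroxy-2,6,6-trimethylcyclohex-1-en-1-yl]-2,7,11-trimethyltrideca-2,4,6,8,10-pentaenal | O=C/C(C)=C/C=C/C=C(C)/C=C/C=C(\C)CCC1=C(C)C[C@@H](O)CC1(C)C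
F10 | step 11 | (1R)-4-[(3E,5E,7E,9E,11E)-13-hydroxy-3,8,12-trimethyltrideca-3,5,7,9,11-pentaen-1-yl]-3,5,5-trimethylcyclohex-3-en-1-ol | OC/C(C)=C/C=C/C=C(C)/C=C/C=C(\C)CCC1=C(C)C[C@@H](O)CC1(C)C
F11 | step 11 | tributyl{(2E,4E,6E,8E,10E)-13-[(4R)-4-hydroxy-2,6,6-trimethylcyclohex-1-en-1-yl]-2,7,11-trimethyltrideca-2,4,6,8,10-pentaen-1-yl}phosphonium bromide | CCCC[P+](CCCC)(CCCC)C/C(C)=C/C=C/C=C(C)/C=C/C=C(\C)CCC1=C(C)C[C@@H](O)CC1(C)C.[Br-]
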